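**Retrosynthetic overview**
1. Target 25 ⇐ global desilylation of tetrasilyl enone 24 ⇐ allylic C–H oxidation (ring CH2, C16) of cyclohexene 23.
2. 23 ⇐ copper-catalysed sp3–sp3 coupling (C12–C13) of neopentyl Grignard reagent 22 (ring part, from iodide 6) with tosylate 21 (C1–C12 chain).
3. Ring part ⇐ aldehyde 4 ⇐ amine-catalysed asymmetric Diels–Alder reaction of enal 3 with silyloxydiene 2 (the only ring, formed first in its branch; sets C14, C15, C19).
4. Chain 21 ⇐ C10 by organocatalytic transfer hydrogenation of enal 18 ⇐ ketone 16 ⇐ C3/C4 by phosphoric-acid-catalysed anti-allylboration of aldehyde 13 with boronate 8.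
5. 13 ⇐ C6 by catalyst-controlled Mukaiyama aldol of 11 ⇐ C7 by enamine Michael addition of propanal to methyl vinyl ketone.

Assumption: carbons are labelled C1–C19 along the main chain in the order of the target SMILES (Ca = the CH2OH carbon), and 1, 3, 7, 9, 10, 12 and the phosphonate of step 11 are taken as purchasable achiral materials.

**Route**

Step 1
Reactants: 1 pent-4-en-2-one
Product: 2 (Z)-tert-butyldimethyl(penta-2,4-dien-2-yloxy)silane
Conditions: TBSOTf (1.1 equiv), Et3N (1.5 equiv), CH2Cl2, 0 °C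
Reagents that add atoms: tert-butyldimethylsilyl triflate, CC(C)(C)[Si](C)(C)OS(=O)(=O)C(F)(F)F
Why: Soft enolisation (silyl enol ether formation) removes the doubly activated C3–H (α to C=O and allylic) and gives the conjugated dienol ether, the Z isomer (OSi cis to the vinyl group) being the usual outcome of internal enolisation of a methyl ketone under amine/silyl triflate conditions.

Step 2
Reactants: 3 (E)-2-methylpent-2-enal; 2 (Z)-tert-butyldimethyl(penta-2,4-dien-2-yloxy)silane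
Product: 4 (1R,2R,6S)-2-[(tert-butyldimethylsilyl)oxy]-6-ethyl-1,2-dimethylcyclohex-3-ene-1-carbaldehyde
Conditions: 9-amino-9-deoxy-epi-quinidine (20 mol %), CF3CO2H (30 mol %), toluene, 0 °C
Reagents that add atoms: none
Why: Proposed new method: iminium-ion (LUMO-lowering) catalysis of a Diels–Alder reaction between an α,β-dialkyl enal and a ketone-derived 1-methyl-1-silyloxy diene, a pairing not yet shown; condensation of 3 with the primary amine gives the E-iminium ion, which removes the free C=O (no Mukaiyama aldol or hetero-Diels–Alder path), the electron-rich diene bonds first through its CH2 terminus to the iminium β-carbon (C15–C16, "ortho" orientation) and the enamine carbon then closes onto the silyloxy-bearing terminus (C14–C19) in a concerted but asynchronous endo transition state, so the E geometry of 3 puts ethyl cis to the C14 methyl, the Z geometry of 2 (OTBS inside) with the iminium group endo puts OTBS trans to the formyl group, and the protonated quinuclidine blocks one iminium face to set the absolute configuration (the pseudo-enantiomeric quinine-derived amine is used if the sense is opposite); the closest known reaction types are the amine-catalysed Diels–Alder reaction of enals with acyclic oxygenated dienes, Mukaiyama–Michael additions of silyl enol ethers to iminium ions, and primary-amine iminium activation of this same enal in conjugate additions.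

Step 3
Reactants: 4 (1R,2R,6S)-2-[(tert-butyldimethylsilyl)oxy]-6-ethyl-1,2-dimethylcyclohex-3-ene-1-carbaldehyde
Product: 5 [(1S,2R,6S)-2-[(tert-butyldimethylsilyl)oxy]-6-ethyl-1,2-dimethylcyclohex-3-en-1-yl]methanol
Conditions: NaBH4, MeOH, 0 °C
Reagents that add atoms: none
Why: Borohydride reduction of the non-enolisable neopentyl aldehyde; no stereocentre is touched.

Step 4
Reactants: 5 [(1S,2R,6S)-2-[(tert-butyldimethylsilyl)oxy]-6-ethyl-1,2-dimethylcyclohex-3-en-1-yl]methanol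
Product: 6 tert-butyl{[(1R,5S,6R)-5-ethyl-6-(iodomethyl)-1,6-dimethylcyclohex-2-en-1-yl]oxy}dimethylsilane
Conditions: PPh3, I2, imidazole, toluene, 80 °C
Reagents that add atoms: iodine, [I][I]
Why: Appel-type iodination, in which iodide displaces the oxyphosphonium of the neopentyl alcohol at elevated temperature, a substitution that works on hindered primary carbinols without skeletal change.

Step 5
Reactants: 7 (Z)-4-[(tert-butyldimethylsilyl)oxy]but-2-en-1-ol
Product: 8 (E)-tert-butyldimethyl{[4-(4,4,5,5-tetramethyl-1,3,2-dioxaborolan-2-yl)but-2-en-1-yl]oxy}silane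
Conditions: B2pin2, Pd(MeCN)4(BF4)2 (5 mol %), DMSO–MeOH, 50 °C
Reagents that add atoms: bis(pinacolato)diboron, CC1(C)OB(OC1(C)C)B1OC(C)(C)C(C)(C)O1
Why: Palladium-catalysed borylation of an allylic alcohol through a π-allyl intermediate gives the linear allylboronate, and syn–anti equilibration of the π-allyl delivers the E isomer from the Z alcohol.

Step 6
Reactants: 9 propanal; 10 but-3-en-2-one (methyl vinyl ketone)
Product: 11 (R)-2-methyl-5-oxohexanal
Conditions: (S)-2-[methoxy(diphenyl)methyl]pyrrolidine (5 mol %), ethyl 3,4-dihydroxybenzoate (20 mol %), neat, 4 °C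
Reagents that add atoms: none
Why: Enamine-catalysed Michael addition of an aldehyde to an enone; one face of the E-enamine of propanal is shielded by the diarylmethyl group, so C7 is formed as the R centre (the first stereocentre of this branch).

Step 7
Reactants: 11 (R)-2-methyl-5-oxohexanal; 12 tert-butyldimethyl(vinyloxy)silane
Product: 13 (3S,4R)-3-[(tert-butyldimethylsilyl)oxy]-4-methyl-7-oxooctanal
Conditions: chiral imidodiphosphorimidate (IDPi) Brønsted acid (1 mol %), CH2Cl2, −60 °C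
Reagents that add atoms: none
Why: Catalytic asymmetric Mukaiyama aldol addition (single aldolisation of an acetaldehyde enolsilane with silyl transfer to the new oxygen) inside the confined chiral ion pair; the catalyst enantiomer is chosen to set C6 as S, anti to the C7 methyl (the anti-Felkin sense, a mismatched but catalyst-controlled case), and the aldehyde reacts far faster than the methyl ketone.

Step 8
Reactants: 13 (3S,4R)-3-[(tert-butyldimethylsilyl)oxy]-4-methyl-7-oxooctanal; 8 (E)-tert-butyldimethyl{[4-(4,4,5,5-tetramethyl-1,3,2-dioxaborolan-2-yl)but-2-en-1-yl]oxy}silane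
Product: 14 (5R,6S,8R,9R)-6-[(tert-butyldimethylsilyl)oxy]-9-{[(tert-butyldimethylsilyl)oxy]methyl}-8-hydroxy-5-methylundec-10-en-2-one
Conditions: (S)-TRIP phosphoric acid (5 mol %), 4 Å MS, toluene, −30 °C; aq. NaHCO3 work-up
Reagents that add atoms: none
Why: Chiral phosphoric acid-catalysed allylboration through a chair-like six-membered transition state, in which the E geometry of 8 gives the anti relationship between C3–CH2OTBS and C4–OH and the catalyst selects the aldehyde face that makes C4 R (1,3-syn to the C6 oxygen); the ketone is inert.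

Step 9
Reactants: 14 (5R,6S,8R,9R)-6-[(tert-butyldimethylsilyl)oxy]-9-{[(tert-butyldimethylsilyl)oxy]methyl}-8-hydroxy-5-methylundec-10-en-2-one
Product: 15 (5R,6S,8R,9R)-6,8-bis[(tert-butyldimethylsilyl)oxy]-9-{[(tert-butyldimethylsilyl)oxy]methyl}-5-methylundec-10-en-2-one
Conditions: TBSOTf, 2,6-lutidine, CH2Cl2, −78 °C
Reagents that add atoms: tert-butyldimethylsilyl triflate, CC(C)(C)[Si](C)(C)OS(=O)(=O)C(F)(F)F
Why: Silyl ether formation of the secondary alcohol at low temperature, where the methyl ketone is not enolised by the hindered pyridine base.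

Step 10
Reactants: 15 (5R,6S,8R,9R)-6,8-bis[(tert-butyldimethylsilyl)oxy]-9-{[(tert-butyldimethylsilyl)oxy]methyl}-5-methylundec-10-en-2-one
Product: 16 (5R,6S,8R,9R)-6,8-bis[(tert-butyldimethylsilyl)oxy]-9-{[(tert-butyldimethylsilyl)oxy]methyl}-5-methylundecan-2-one
Conditions: H2 (1 atm), Pd/C, EtOAc, rt
Reagents that add atoms: none
Why: Heterogeneous catalytic hydrogenation turns the terminal vinyl group into the C1–C2 ethyl group; ketone, silyl ethers and the C3 configuration are untouched.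

Step 11
Reactants: 16 (5R,6S,8R,9R)-6,8-bis[(tert-butyldimethylsilyl)oxy]-9-{[(tert-butyldimethylsilyl)oxy]methyl}-5-methylundecan-2-one
Product: 18 (2E,6R,7S,9R,10R)-7,9-bis[(tert-butyldimethylsilyl)oxy]-10-{[(tert-butyldimethylsilyl)oxy]methyl}-3,6-dimethyldodec-2-enal (E/Z mixture), via N-cyclohexyl unsaturated aldimine 17 (not isolated)
Conditions: diethyl [2-(cyclohexylamino)vinyl]phosphonate, NaH, THF, 0 °C to rt; then (CO2H)2, H2O–toluene, rt
Reagents that add atoms: diethyl [2-(cyclohexylamino)vinyl]phosphonate, CCOP(=O)(OCC)/C=C/NC1CCCCC1; water, O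
Why: Horner–Wadsworth–Emmons formyl-olefination, in which the sodium salt of the aminovinylphosphonate adds to the methyl ketone and loses phosphate to give the unsaturated aldimine, which mild aqueous acid hydrolyses to the enal (both geometric isomers are used in the next step).

Step 12
Reactants: 18 (2E,6R,7S,9R,10R)-7,9-bis[(tert-butyldimethylsilyl)oxy]-10-{[(tert-butyldimethylsilyl)oxy]methyl}-3,6-dimethyldodec-2-enal
Product: 20 (3S,6R,7S,9R,10R)-7,9-bis[(tert-butyldimethylsilyl)oxy]-10-{[(tert-butyldimethylsilyl)oxy]methyl}-3,6-dimethyldodecan-1-ol, via saturated aldehyde 19 (not isolated)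
Conditions: Hantzsch ester (1.2 equiv), morpholinium (S)-TRIP phosphate (20 mol %), 1,4-dioxane, 50 °C; then NaBH4, MeOH, 0 °C
Reagents that add atoms: none
Why: Organocatalytic asymmetric transfer hydrogenation (iminium ion paired with the chiral phosphate, hydride from the Hantzsch ester), in which E and Z iminium ions interconvert and the counteranion directs hydride to one face of C10 to give the 3S centre (catalyst enantiomer chosen by analogy with the citral-to-citronellal reduction); the aldehyde is reduced in the same flask.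

Step 13
Reactants: 20 (3S,6R,7S,9R,10R)-7,9-bis[(tert-butyldimethylsilyl)oxy]-10-{[(tert-butyldimethylsilyl)oxy]methyl}-3,6-dimethyldodecan-1-ol
Product: 21 (3S,6R,7S,9R,10R)-7,9-bis[(tert-butyldimethylsilyl)oxy]-10-{[(tert-butyldimethylsilyl)oxy]methyl}-3,6-dimethyldodecyl 4-methylbenzenesulfonate
Conditions: TsCl, Et3N, DMAP (cat.), CH2Cl2, 0 °C to rt
Reagents that add atoms: 4-methylbenzenesulfonyl chloride, Cc1ccc(cc1)S(Cl)(=O)=O
Why: Sulfonylation of the unhindered primary alcohol gives the electrophile for the fragment coupling.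

Step 14
Reactants: 6 tert-butyl{[(1R,5S,6R)-5-ethyl-6-(iodomethyl)-1,6-dimethylcyclohex-2-en-1-yl]oxy}dimethylsilane; 21 (3S,6R,7S,9R,10R)-7,9-bis[(tert-butyldimethylsilyl)oxy]-10-{[(tert-butyldimethylsilyl)oxy]methyl}-3,6-dimethyldodecyl 4-methylbenzenesulfonate
Product: 23 tert-butyl{[(1R,5S,6R)-6-[(4R,7R,8S,10R,11R)-8,10-bis[(tert-butyldimethylsilyl)oxy]-11-{[(tert-butyldimethylsilyl)oxy]methyl}-4,7-dimethyltridecyl]-5-ethyl-1,6-dimethylcyclohex-2-en-1-yl]oxy}dimethylsilane, via neopentyl Grignard reagent 22 (not isolated)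
Conditions: 6 (1.4 equiv), activated Mg turnings, THF, 45 °C; then 21, CuCl2 (3 mol %), 1-phenylpropyne (15 mol %), THF, 0 °C to rt
Reagents that add atoms: none
Why: Copper-catalysed Kumada-type sp3–sp3 coupling, in which the neopentyl Grignard reagent made by magnesium insertion displaces the primary tosylate through an alkyne-stabilised alkylcopper species; no stereocentre is involved and the ring alkene is untouched.

Step 15
Reactants: 23 tert-butyl{[(1R,5S,6R)-6-[(4R,7R,8S,10R,11R)-8,10-bis[(tert-butyldimethylsilyl)oxy]-11-{[(tert-butyldimethylsilyl)oxy]methyl}-4,7-dimethyltridecyl]-5-ethyl-1,6-dimethylcyclohex-2-en-1-yl]oxy}dimethylsilane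
Product: 24 (4R,5R,6R)-4-[(tert-butyldimethylsilyl)oxy]-5-[(4R,7R,8S,10R,11R)-8,10-bis[(tert-butyldimethylsilyl)oxy]-11-{[(tert-butyldimethylsilyl)oxy]methyl}-4,7-dimethyltridecyl]-6-ethyl-4,5-dimethylcyclohex-2-en-1-one
Conditions: Rh2(cap)4 (1 mol %, cap = caprolactamate), t-BuOOH (70 % aq., 5 equiv), K2CO3, CH2Cl2, rt
Reagents that add atoms: tert-butyl hydroperoxide, CC(C)(C)OO
Why: Allylic C–H oxidation by tert-butylperoxyl radicals generated by the dirhodium carboxamidate catalyst; C16 is the only allylic CH2 (C19 is fully substituted) and oxygen is delivered to the less hindered terminus of the allyl radical, so the enone forms without moving the double bond.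

Step 16
Reactants: 24 (4R,5R,6R)-4-[(tert-butyldimethylsilyl)oxy]-5-[(4R,7R,8S,10R,11R)-8,10-bis[(tert-butyldimethylsilyl)oxy]-11-{[(tert-butyldimethylsilyl)oxy]methyl}-4,7-dimethyltridecyl]-6-ethyl-4,5-dimethylcyclohex-2-en-1-one
Product: 25 (4R,5R,6R)-5-[(4R,7R,8S,10R,11R)-8,10-dihydroxy-11-(hydroxymethyl)-4,7-dimethyltridecyl]-6-ethyl-4-hydroxy-4,5-dimethylcyclohex-2-en-1-one (CNP0104178.2)
Conditions: HF (48 % aq.), MeCN, rt to 40 °C
Reagents that add atoms: none
Why: Fluoride-mediated global desilylation of the four silyl ethers; the tertiary γ-hydroxy enone tolerates the acidic medium because ionisation at C19 would place a cation next to the enone, and the non-basic conditions protect the epimerisable C15 centre.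

**Compound list**
1 | pent-4-en-2-one | C=CCC(C)=O | starting material
2 | (Z)-tert-butyldimethyl(penta-2,4-dien-2-yloxy)silane | C=C/C=C(/C)O[Si](C)(C)C(C)(C)C | intermediate
3 | (E)-2-methylpent-2-enal | CC/C=C(\C)C=O | starting material
4 | (1R,2R,6S)-2-[(tert-butyldimethylsilyl)oxy]-6-ethyl-1,2-dimethylcyclohex-3-ene-1-carbaldehyde | O=C[C@]1(C)[C@@H](CC)CC=C[C@@]1(C)O[Si](C)(C)C(C)(C)C | intermediate
5 | [(1S,2R,6S)-2-[(tert-butyldimethylsilyl)oxy]-6-ethyl-1,2-dimethylcyclohex-3-en-1-yl]methanol | OC[C@]1(C)[C@@H](CC)CC=C[C@@]1(C)O[Si](C)(C)C(C)(C)C | intermediate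
6 | tert-butyl{[(1R,5S,6R)-5-ethyl-6-(iodomethyl)-1,6-dimethylcyclohex-2-en-1-yl]oxy}dimethylsilane | IC[C@]1(C)[C@@H](CC)CC=C[C@@]1(C)O[Si](C)(C)C(C)(C)C | intermediate
7 | (Z)-4-[(tert-butyldimethylsilyl)oxy]but-2-en-1-ol | OC/C=C\CO[Si](C)(C)C(C)(C)C | starting material
8 | (E)-tert-butyldimethyl{[4-(4,4,5,5-tetramethyl-1,3,2-dioxaborolan-2-yl)but-2-en-1-yl]oxy}silane | CC(C)(C)[Si](C)(C)OC/C=C/CB1OC(C)(C)C(C)(C)O1 | intermediate
9 | propanal | CCC=O | starting material
10 | but-3-en-2-one (methyl vinyl ketone) | CC(=O)C=C | starting material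
11 | (R)-2-methyl-5-oxohexanal | O=C[C@H](C)CCC(C)=O | intermediate
12 | tert-butyldimethyl(vinyloxy)silane | C=CO[Si](C)(C)C(C)(C)C | starting material
13 | (3S,4R)-3-[(tert-butyldimethylsilyl)oxy]-4-methyl-7-oxooctanal | O=CC[C@H](O[Si](C)(C)C(C)(C)C)[C@H](C)CCC(C)=O | intermediate
14 | (5R,6S,8R,9R)-6-[(tert-butyldimethylsilyl)oxy]-9-{[(tert-butyldimethylsilyl)oxy]methyl}-8-hydroxy-5-methylundec-10-en-2-one | C=C[C@H](CO[Si](C)(C)C(C)(C)C)[C@H](O)C[C@H](O[Si](C)(C)C(C)(C)C)[C@H](C)CCC(C)=O | intermediate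
15 | (5R,6S,8R,9R)-6,8-bis[(tert-butyldimethylsilyl)oxy]-9-{[(tert-butyldimethylsilyl)oxy]methyl}-5-methylundec-10-en-2-one | C=C[C@H](CO[Si](C)(C)C(C)(C)C)[C@H](O[Si](C)(C)C(C)(C)C)C[C@H](O[Si](C)(C)C(C)(C)C)[C@H](C)CCC(C)=O | intermediate
16 | (5R,6S,8R,9R)-6,8-bis[(tert-butyldimethylsilyl)oxy]-9-{[(tert-butyldimethylsilyl)oxy]methyl}-5-methylundecan-2-one | CC[C@H](CO[Si](C)(C)C(C)(C)C)[C@H](O[Si](C)(C)C(C)(C)C)C[C@H](O[Si](C)(C)C(C)(C)C)[C@H](C)CCC(C)=O | intermediate
17 | N-cyclohexyl aldimine of enal 18 | CC[C@H](CO[Si](C)(C)C(C)(C)C)[C@H](O[Si](C)(C)C(C)(C)C)C[C@H](O[Si](C)(C)C(C)(C)C)[C@H](C)CC/C(C)=C/C=NC1CCCCC1 | intermediate (not isolated)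
18 | (2E,6R,7S,9R,10R)-7,9-bis[(tert-butyldimethylsilyl)oxy]-10-{[(tert-butyldimethylsilyl)oxy]methyl}-3,6-dimethyldodec-2-enal (major isomer of an E/Z mixture) | CC[C@H](CO[Si](C)(C)C(C)(C)C)[C@H](O[Si](C)(C)C(C)(C)C)C[C@H](O[Si](C)(C)C(C)(C)C)[C@H](C)CC/C(C)=C/C=O | intermediate
19 | (3S,6R,7S,9R,10R)-7,9-bis[(tert-butyldimethylsilyl)oxy]-10-{[(tert-butyldimethylsilyl)oxy]methyl}-3,6-dimethyldodecanal | CC[C@H](CO[Si](C)(C)C(C)(C)C)[C@H](O[Si](C)(C)C(C)(C)C)C[C@H](O[Si](C)(C)C(C)(C)C)[C@H](C)CC[C@H](C)CC=O | intermediate (not isolated)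
20 | (3S,6R,7S,9R,10R)-7,9-bis[(tert-butyldimethylsilyl)oxy]-10-{[(tert-butyldimethylsilyl)oxy]methyl}-3,6-dimethyldodecan-1-ol | CC[C@H](CO[Si](C)(C)C(C)(C)C)[C@H](O[Si](C)(C)C(C)(C)C)C[C@H](O[Si](C)(C)C(C)(C)C)[C@H](C)CC[C@H](C)CCO | intermediate
21 | (3S,6R,7S,9R,10R)-7,9-bis[(tert-butyldimethylsilyl)oxy]-10-{[(tert-butyldimethylsilyl)oxy]methyl}-3,6-dimethyldodecyl 4-methylbenzenesulfonate | CC[C@H](CO[Si](C)(C)C(C)(C)C)[C@H](O[Si](C)(C)C(C)(C)C)C[C@H](O[Si](C)(C)C(C)(C)C)[C@H](C)CC[C@H](C)CCOS(=O)(=O)c1ccc(C)cc1 | intermediate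
22 | iodo{[(1R,2R,6S)-2-[(tert-butyldimethylsilyl)oxy]-6-ethyl-1,2-dimethylcyclohex-3-en-1-yl]methyl}magnesium | I[Mg]C[C@]1(C)[C@@H](CC)CC=C[C@@]1(C)O[Si](C)(C)C(C)(C)C | intermediate (not isolated)
23 | tert-butyl{[(1R,5S,6R)-6-[(4R,7R,8S,10R,11R)-8,10-bis[(tert-butyldimethylsilyl)oxy]-11-{[(tert-butyldimethylsilyl)oxy]methyl}-4,7-dimethyltridecyl]-5-ethyl-1,6-dimethylcyclohex-2-en-1-yl]oxy}dimethylsilane | CC[C@H](CO[Si](C)(C)C(C)(C)C)[C@H](O[Si](C)(C)C(C)(C)C)C[C@H](O[Si](C)(C)C(C)(C)C)[C@H](C)CC[C@H](C)CCC[C@]1(C)[C@@H](CC)CC=C[C@@]1(C)O[Si](C)(C)C(C)(C)C | intermediate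
24 | (4R,5R,6R)-4-[(tert-butyldimethylsilyl)oxy]-5-[(4R,7R,8S,10R,11R)-8,10-bis[(tert-butyldimethylsilyl)oxy]-11-{[(tert-butyldimethylsilyl)oxy]methyl}-4,7-dimethyltridecyl]-6-ethyl-4,5-dimethylcyclohex-2-en-1-one | CC[C@H](CO[Si](C)(C)C(C)(C)C)[C@H](O[Si](C)(C)C(C)(C)C)C[C@H](O[Si](C)(C)C(C)(C)C)[C@H](C)CC[C@H](C)CCC[C@]1(C)[C@@H](CC)C(=O)C=C[C@@]1(C)O[Si](C)(C)C(C)(C)C | intermediate
25 | (4R,5R,6R)-5-[(4R,7R,8S,10R,11R)-8,10-dihydroxy-11-(hydroxymethyl)-4,7-dimethyltridecyl]-6-ethyl-4-hydroxy-4,5-dimethylcyclohex-2-en-1-one | CC[C@H](CO)[C@H](O)C[C@H](O)[C@H](C)CC[C@H](C)CCC[C@]1(C)[C@@H](CC)C(=O)C=C[C@@]1(C)O | target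

**Step count and risks**

Total: 16 steps (ring branch steps 1–4, boronate step 5, chain steps 6–13, union and end game steps 14–16). Longest linear sequence: 11 steps (steps 6–16, from propanal and methyl vinyl ketone).

The three steps most likely to fail:

Step 2 (the proposed new Diels–Alder reaction). The hindered iminium ion may react too slowly, the diene may add in its s-trans form to give an open-chain Michael product, or the dienol ether may be hydrolysed. The fallback uses only established reactions and makes the C19 centre by substrate-controlled Grignard addition instead of by cycloaddition. It sets out from 3 and comes back at 6. Commercial crotonaldehyde is silylated (TBSOTf, Et3N) to (E)-tert-butyl(buta-1,3-dien-1-yloxy)dimethylsilane F1. A triflimide-activated chiral oxazaborolidine (boron Lewis acid, CH2Cl2, −78 °C), an established catalyst class for α-substituted enals with 1-silyloxybutadienes, then gives the endo adduct (1R,2S,6S)-2-[(tert-butyldimethylsilyl)oxy]-6-ethyl-1-methylcyclohex-3-ene-1-carbaldehyde F2 with C14 and C15 as in 4. NaBH4 gives [(1S,2S,6S)-2-[(tert-butyldimethylsilyl)oxy]-6-ethyl-1-methylcyclohex-3-en-1-yl]methanol F3, and PPh3/I2/imidazole gives tert-butyl{[(1S,5S,6R)-5-ethyl-6-(iodomethyl)-6-methylcyclohex-2-en-1-yl]oxy}dimethylsilane F4. HF·pyridine frees (1S,5S,6R)-5-ethyl-6-(iodomethyl)-6-methylcyclohex-2-en-1-ol F5, and Dess–Martin periodinane gives (5S,6R)-5-ethyl-6-(iodomethyl)-6-methylcyclohex-2-en-1-one F6. MeMgBr with CeCl3 (THF, −78 °C) adds 1,2 from the face anti to the pseudoaxial C14 methyl group (ethyl equatorial) to give (1R,5S,6R)-5-ethyl-6-(iodomethyl)-1,6-dimethylcyclohex-2-en-1-ol F7. TBSOTf/2,6-lutidine then returns 6.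

Step 7 (mismatched, anti-Felkin Mukaiyama aldol on an epimerisable aldehyde). The fallback replaces the open transition state by a closed allylboration followed by oxidative cleavage. It sets out from 11 and comes back at 13. (S)-TRIP phosphoric acid-catalysed allylboration with allylboronic acid pinacol ester (toluene, −30 °C; the methyl ketone is inert) gives (5R,6S)-6-hydroxy-5-methylnon-8-en-2-one F8. TBSOTf/2,6-lutidine gives (5R,6S)-6-[(tert-butyldimethylsilyl)oxy]-5-methylnon-8-en-2-one F9. Ozonolysis (O3, CH2Cl2, −78 °C, then PPh3) returns 13.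

Step 14 (formation and coupling of a very hindered neopentyl Grignard reagent). The fallback joins the fragments by olefination and restores the enone afterwards. It sets out from 4 and 21 and comes back at 24. Allylic oxidation of 4 (CrO3, 3,5-dimethylpyrazole, CH2Cl2, −20 °C) gives (1R,2R,6R)-2-[(tert-butyldimethylsilyl)oxy]-6-ethyl-1,2-dimethyl-5-oxocyclohex-3-ene-1-carbaldehyde F10. Heating 21 with PPh3 (MeCN, 80 °C) gives [(3S,6R,7S,9R,10R)-7,9-bis[(tert-butyldimethylsilyl)oxy]-10-{[(tert-butyldimethylsilyl)oxy]methyl}-3,6-dimethyldodecyl]triphenylphosphonium 4-methylbenzenesulfonate F11. Wittig olefination (NaN(SiMe3)2, THF, −78 °C) of the aldehyde group of F10 gives the Z-alkenyl enone F12. H2 over Pd/C saturates both the new alkene and the enone C=C to give the cyclohexanone F13. LiN(iPr)2/Me3SiCl (THF, −78 °C) gives the less substituted trimethylsilyl enol ether F14, and Saegusa–Ito dehydrogenation (Pd(OAc)2, MeCN, rt) returns 24.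

**Further compounds**
F1 | step 2 | (E)-tert-butyl(buta-1,3-dien-1-yloxy)dimethylsilane | C=C/C=C/O[Si](C)(C)C(C)(C)C
F2 | step 2 | (1R,2S,6S)-2-[(tert-butyldimethylsilyl)oxy]-6-ethyl-1-methylcyclohex-3-ene-1-carbaldehyde | O=C[C@]1(C)[C@@H](CC)CC=C[C@@H]1O[Si](C)(C)C(C)(C)C
F3 | step 2 | [(1S,2S,6S)-2-[(tert-butyldimethylsilyl)oxy]-6-ethyl-1-methylcyclohex-3-en-1-yl]methanol | OC[C@]1(C)[C@@H](CC)CC=C[C@@H]1O[Si](C)(C)C(C)(C)C
F4 | step 2 | tert-butyl{[(1S,5S,6R)-5-ethyl-6-(iodomethyl)-6-methylcyclohex-2-en-1-yl]oxy}dimethylsilane | IC[C@]1(C)[C@@H](CC)CC=C[C@@H]1O[Si](C)(C)C(C)(C)C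
F5 | step 2 | (1S,5S,6R)-5-ethyl-6-(iodomethyl)-6-methylcyclohex-2-en-1-ol | IC[C@]1(C)[C@@H](CC)CC=C[C@@H]1O
F6 | step 2 | (5S,6R)-5-ethyl-6-(iodomethyl)-6-methylcyclohex-2-en-1-one | IC[C@]1(C)[C@@H](CC)CC=CC1=O
F7 | step 2 | (1R,5S,6R)-5-ethyl-6-(iodomethyl)-1,6-dimethylcyclohex-2-en-1-ol | IC[C@]1(C)[C@@H](CC)CC=C[C@@]1(C)O
F8 | step 7 | (5R,6S)-6-hydroxy-5-methylnon-8-en-2-one | C=CC[C@H](O)[C@H](C)CCC(C)=O
F9 | step 7 | (5R,6S)-6-[(tert-butyldimethylsilyl)oxy]-5-methylnon-8-en-2-one | C=CC[C@H](O[Si](C)(C)C(C)(C)C)[C@H](C)CCC(C)=O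
F10 | step 14 | (1R,2R,6R)-2-[(tert-butyldimethylsilyl)oxy]-6-ethyl-1,2-dimethyl-5-oxocyclohex-3-ene-1-carbaldehyde | O=C[C@]1(C)[C@@H](CC)C(=O)C=C[C@@]1(C)O[Si](C)(C)C(C)(C)C
F11 | step 14 | [(3S,6R,7S,9R,10R)-7,9-bis[(tert-butyldimethylsilyl)oxy]-10-{[(tert-butyldimethylsilyl)oxy]methyl}-3,6-dimethyldodecyl]triphenylphosphonium 4-methylbenzenesulfonate | CC[C@H](CO[Si](C)(C)C(C)(C)C)[C@H](O[Si](C)(C)C(C)(C)C)C[C@H](O[Si](C)(C)C(C)(C)C)[C@H](C)CC[C@H](C)CC[P+](c1ccccc1)(c1ccccc1)c1ccccc1.Cc1ccc(cc1)S(=O)(=O)[O-]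
F12 | step 14 | (4R,5R,6R)-4-[(tert-butyldimethylsilyl)oxy]-5-[(1Z,4S,7R,8S,10R,11R)-8,10-bis[(tert-butyldimethylsilyl)oxy]-11-{[(tert-butyldimethylsilyl)oxy]methyl}-4,7-dimethyltridec-1-en-1-yl]-6-ethyl-4,5-dimethylcyclohex-2-en-1-one | CC[C@H](CO[Si](C)(C)C(C)(C)C)[C@H](O[Si](C)(C)C(C)(C)C)C[C@H](O[Si](C)(C)C(C)(C)C)[C@H](C)CC[C@H](C)C/C=C\[C@]1(C)[C@@H](CC)C(=O)C=C[C@@]1(C)O[Si](C)(C)C(C)(C)C
F13 | step 14 | (2R,3R,4R)-4-[(tert-butyldimethylsilyl)oxy]-3-[(4R,7R,8S,10R,11R)-8,10-bis[(tert-butyldimethylsilyl)oxy]-11-{[(tert-butyldimethylsilyl)oxy]methyl}-4,7-dimethyltridecyl]-2-ethyl-3,4-dimethylcyclohexan-1-one | CC[C@H](CO[Si](C)(C)C(C)(C)C)[C@H](O[Si](C)(C)C(C)(C)C)C[C@H](O[Si](C)(C)C(C)(C)C)[C@H](C)CC[C@H](C)CCC[C@]1(C)[C@@H](CC)C(=O)CC[C@@]1(C)O[Si](C)(C)C(C)(C)C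
F14 | step 14 | trimethylsilyl enol ether (C16=C17) of F13 | CC[C@H](CO[Si](C)(C)C(C)(C)C)[C@H](O[Si](C)(C)C(C)(C)C)C[C@H](O[Si](C)(C)C(C)(C)C)[C@H](C)CC[C@H](C)CCC[C@]1(C)[C@@H](CC)C(O[Si](C)(C)C)=CC[C@@]1(C)O[Si](C)(C)C(C)(C)C
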